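The quinone ring (C1 carbonyl flanked by C2–OMe and chain-bearing C6; C4 the other carbonyl) hides a 5-alkylresorcinol, the meta C2/C4 oxygen pattern of a polyketide. It is therefore cut into a two-carbon piece (C1, C2: dimethyl malonate) and a four-carbon piece (C3–C6: the enone made from the chain aldehyde). One Michael–Dieckmann annulation joins them, forming C1–C6 and then C2–C3, and after in-flask decarboxylation gives a 5-substituted cyclohexane-1,3-dione. Iodine–methanol aromatisation delivers the resorcinol monomethyl ether, and Teuber oxidation para to the phenol turns the former malonate CH (C1) into the quinone carbonyl.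

Key step: step 2

Remark: dione 9 has a mirror plane, so its two carbonyl carbons are equivalent and etherifying either gives the same compound 11; the text counts the malonate-derived one as C2. Intermediates 6, 7, 8 and 10 are racemic and the target is achiral.

Step 1
Reactants: 1 16-hydroxyhexadecanoic acid; 2 1-(triphenylphosphoranylidene)propan-2-one
Product: 4 (E)-18-oxononadec-16-enoic acid, via 16-oxohexadecanoic acid 3 (not isolated)
Conditions: PhI(OAc)2 (1.1 equiv), TEMPO (2,2,6,6-tetramethylpiperidin-1-oxyl, 0.1 equiv), CH2Cl2, rt; then 2 (1.3 equiv), 40 °C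
Reagents that add atoms: none
Why: One-pot TEMPO/PhI(OAc)2 oxidation–Wittig olefination: the oxidation stops at aldehyde 3 in dry CH2Cl2 and the ketone-stabilised ylide tolerates the acetic acid the oxidant releases anyway, so the free chain acid needs no protection; the stabilised ylide should give mainly the E alkene, whose geometry is erased in step 2.

Step 2
Reactants: 4 (E)-18-oxononadec-16-enoic acid; 5 dimethyl malonate
Product: 9 15-(3,5-dioxocyclohexyl)pentadecanoic acid, via malonate Michael adduct 6 (not isolated), via cyclic keto ester 7 (not isolated), via keto diacid 8 (not isolated)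
Conditions: NaOMe (2.3 equiv), MeOH, reflux; then 2 M NaOH (aq), reflux; then HCl (aq) to pH 1, 80 °C
Reagents that add atoms: none
Why: Sodiomalonate adds in conjugate fashion to the enone of 4 (Michael addition; malonate CH to the chain-bearing β-carbon, the later C1–C6 bond), and the equilibrating methyl-side ketone enolate then attacks one malonate ester with loss of methoxide (Claisen/Dieckmann condensation; acetyl carbon to ester carbonyl, the later C2–C3 bond). The closest known reaction type is the Michael–Claisen annulation of enones with malonates used for dimedone and 5-alkylresorcinols, including the same in-flask saponification and decarboxylation of the β-keto acid 8. The single ring closes by a 6-exo-trig acyl substitution (6-(enolexo)-exo-trig for the enolate). The chain-bearing and ester-bearing ring carbons of 7 are new stereocentres under no control (racemic, trans expected by equilibration); the second is lost on decarboxylation, 9 is achiral and the first becomes sp2 in step 3. The step needs 1,4- over 1,2-addition, secured by the soft stabilised malonate anion, and closure through the methyl-side enolate, secured because the internal CH2 could only close a four-membered ring and because the product is drained off as its stabilised 1,3-dicarbonyl enolate. The chain carboxylate, formed at once by the first equivalent of NaOMe, is inert throughout.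

Step 3
Reactants: 9 15-(3,5-dioxocyclohexyl)pentadecanoic acid
Product: 11 methyl 15-(3-hydroxy-5-methoxyphenyl)pentadecanoate, via methoxyenone ester 10 (not isolated)
Conditions: I2 (1.5 equiv), MeOH, reflux
Reagents that add atoms: methanol, CO
Why: Iodine–methanol aromatisation of a cyclohexane-1,3-dione: HI formed in situ catalyses enol ether formation and Fischer esterification of the chain acid, α-iodination of 10 next to the carbonyl and loss of HI give the dienone tautomer of the phenol, and because 9 is symmetric only one monomethyl ether can form while the phenol OH cannot be etherified by MeOH.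

Step 4
Reactants: 11 methyl 15-(3-hydroxy-5-methoxyphenyl)pentadecanoate
Product: 12 15-(3-hydroxy-5-methoxyphenyl)pentadecanoic acid
Conditions: LiOH·H2O (3 equiv), THF/MeOH/H2O, rt; then 1 M HCl
Reagents that add atoms: lithium hydroxide, [Li+].[OH-]
Why: Saponification of an unhindered methyl ester, to which the phenol and the aryl methyl ether are stable; it is placed here so that no base meets the base-sensitive methoxyquinone.

Step 5
Reactants: 12 15-(3-hydroxy-5-methoxyphenyl)pentadecanoic acid
Product: 13 15-(5-methoxy-3,6-dioxocyclohexa-1,4-dien-1-yl)pentadecanoic acid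
Conditions: (KSO3)2NO (Fremy's salt, 2.5 equiv), KH2PO4 (aq), acetone, 0 °C to rt
Reagents that add atoms: potassium nitrosodisulfonate (Fremy's salt), [K+].[K+].[O-]S(=O)(=O)N([O])S(=O)(=O)[O-]
Why: Teuber oxidation: one nitrosodisulfonate radical abstracts the phenolic hydrogen and a second adds at the unsubstituted para position between OMe and the chain, which collapses to the para-quinone; the free para position should secure the 1,4- over a 1,2-quinone and the carboxylic acid is inert.

Compound list
1 | 16-hydroxyhexadecanoic acid | OCCCCCCCCCCCCCCCC(=O)O | starting material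
2 | 1-(triphenylphosphoranylidene)propan-2-one | CC(=O)C=P(c1ccccc1)(c1ccccc1)c1ccccc1 | starting material
3 | 16-oxohexadecanoic acid | O=CCCCCCCCCCCCCCCC(=O)O | intermediate
4 | (E)-18-oxononadec-16-enoic acid | CC(=O)/C=C/CCCCCCCCCCCCCCC(=O)O | intermediate
5 | dimethyl malonate | COC(=O)CC(=O)OC | starting material
6 | 16-(1,3-dimethoxy-1,3-dioxopropan-2-yl)-18-oxononadecanoic acid (racemic) | CC(=O)CC(CCCCCCCCCCCCCCC(=O)O)C(C(=O)OC)C(=O)OC | intermediate
7 | methyl 2-(14-carboxytetradecyl)-4,6-dioxocyclohexane-1-carboxylate (racemic, formed as its sodium enolate) | COC(=O)C1C(CCCCCCCCCCCCCCC(=O)O)CC(=O)CC1=O | intermediate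
8 | 2-(14-carboxytetradecyl)-4,6-dioxocyclohexane-1-carboxylic acid (racemic) | OC(=O)C1C(CCCCCCCCCCCCCCC(=O)O)CC(=O)CC1=O | intermediate
9 | 15-(3,5-dioxocyclohexyl)pentadecanoic acid | O=C1CC(CCCCCCCCCCCCCCC(=O)O)CC(=O)C1 | intermediate
10 | methyl 15-(3-methoxy-5-oxocyclohex-3-en-1-yl)pentadecanoate (racemic) | COC1=CC(=O)CC(CCCCCCCCCCCCCCC(=O)OC)C1 | intermediate
11 | methyl 15-(3-hydroxy-5-methoxyphenyl)pentadecanoate | COC(=O)CCCCCCCCCCCCCCc1cc(O)cc(OC)c1 | intermediate
12 | 15-(3-hydroxy-5-methoxyphenyl)pentadecanoic acid | OC(=O)CCCCCCCCCCCCCCc1cc(O)cc(OC)c1 | intermediate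
13 | 15-(5-methoxy-3,6-dioxocyclohexa-1,4-dien-1-yl)pentadecanoic acid | COC1=CC(=O)C=C(CCCCCCCCCCCCCCC(=O)O)C1=O | target

Total step count: 5
Longest linear sequence: 5 steps (1 to 13)

Steps most likely to fail

Step 3. The aromatisation may run on to the dimethyl ether through a bis-enol ether, iodinate the electron-rich ring, or stall at the enol ether stage. The fallback sets out from 9 and comes back at 11. Compound 9 is first turned on purpose into methoxyenone ester 10 (MeOH, HC(OMe)3, TsOH·H2O, reflux), which is isolated. Kinetic deprotonation of 10 at the CH2 between the carbonyl and the chain-bearing carbon (LDA, THF, −78 °C) and trapping with PhSeCl should give methyl 15-[5-methoxy-3-oxo-2-(phenylselanyl)cyclohex-4-en-1-yl]pentadecanoate F1. Oxidation (H2O2, pyridine, CH2Cl2, 0 °C) and selenoxide syn-elimination should give the cross-conjugated dienone, which tautomerises to 11.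

Step 5. The radical oxidation may attack an ortho position and give a 1,2-quinone, over-oxidise the electron-rich product, or run poorly because the soap-like substrate aggregates in the aqueous buffer. The fallback sets out from 12 and comes back at 13. Azo coupling of the phenoxide of 12 with 4-sulfobenzenediazonium chloride (from sulfanilic acid, NaNO2, HCl; then aq NaOH, 0 °C) should place the azo group para to the hydroxyl, giving 15-{5-hydroxy-3-methoxy-2-[(E)-(4-sulfophenyl)diazenyl]phenyl}pentadecanoic acid F2. Reductive cleavage (Na2S2O4, aq NaOH, 60 °C) gives 15-(2-amino-5-hydroxy-3-methoxyphenyl)pentadecanoic acid F3. Oxidation of this para-aminophenol (FeCl3, dilute HCl, rt) and hydrolysis of the quinone imine give 13.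

Step 1. The ketone-stabilised ylide may olefinate the aliphatic aldehyde only sluggishly in the acidic one-pot medium, leaving time for aldehyde self-condensation or over-oxidation, and the free hydroxy acid may dissolve poorly in CH2Cl2. The fallback sets out from 1 and comes back at 9. Fischer esterification of 1 (MeOH, H2SO4, reflux) gives methyl 16-hydroxyhexadecanoate F4. Swern oxidation ((COCl)2, DMSO, Et3N, CH2Cl2, −78 °C) gives methyl 16-oxohexadecanoate F5, which is isolated. A separate Wittig reaction with 2 (toluene, 80 °C) gives methyl (E)-18-oxononadec-16-enoate F6. F6 is carried through the conditions of step 2 in place of 4; its chain ester is cleaved in the NaOH stage, so the sequence rejoins at 9.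

Further compounds
F1 | step 3 | methyl 15-[5-methoxy-3-oxo-2-(phenylselanyl)cyclohex-4-en-1-yl]pentadecanoate (racemic, trans expected) | COC1=CC(=O)C([Se]c2ccccc2)C(CCCCCCCCCCCCCCC(=O)OC)C1
F2 | step 5 | 15-{5-hydroxy-3-methoxy-2-[(E)-(4-sulfophenyl)diazenyl]phenyl}pentadecanoic acid | OC(=O)CCCCCCCCCCCCCCc1cc(O)cc(OC)c1/N=N/c1ccc(cc1)S(=O)(=O)O
F3 | step 5 | 15-(2-amino-5-hydroxy-3-methoxyphenyl)pentadecanoic acid | OC(=O)CCCCCCCCCCCCCCc1cc(O)cc(OC)c1N
F4 | step 1 | methyl 16-hydroxyhexadecanoate | COC(=O)CCCCCCCCCCCCCCCO
F5 | step 1 | methyl 16-oxohexadecanoate | COC(=O)CCCCCCCCCCCCCCC=O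
F6 | step 1 | methyl (E)-18-oxononadec-16-enoate | CC(=O)/C=C/CCCCCCCCCCCCCCC(=O)OC
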